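## Structural features

The target is an unbranched C25 chain that ends in three heterocycles: a 3-methyltetronic acid (ring A: O1, C2–C5), a 3,4-disubstituted furan (ring B) attached at C14, and a 3-substituted furan (ring C) joined to ring B through one CH2 group. Ring A is linked to the chain by an exocyclic Z C5=C6 double bond, and ring B by an (11E,13E)-diene whose C11=C12 bond is trisubstituted (methyl on C11). The only stereocenter is C7 (S). It has no stereogenic neighbour and bears H, CH3, the C8 methylene chain and the sp2 carbon C6, so no adjacent functional group can be used to control it. Once ring A exists, C7–H is allylic and vinylogously acidified through C5=C6 and the lactone, so strong base late in the synthesis threatens the configuration. The fragile parts are the two furans and the furyl diene (acid, oxidants), the enol-lactone of ring A (hydride, nucleophiles) and the free vinylogous acid at C4–OH. The real difficulty is to set an isolated methyl-bearing center absolutely and to attach it to a Z-ylidene without epimerisation. A C5≡C6 alkyne on C7 is the direct precursor of the Z ylidene (anti oxy-metalation), so the key step makes C7 as a C–B center and passes it to an alkynyl carbon with retention.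

## Logic of the disconnections

40 to 39: the C4 enol is capped as its methyl ether. No skeletal bond is cut. The gain is that the acidic, metal-binding vinylogous acid is absent from all bond-forming steps. The forward demand is a demethylation that is neither basic nor acidic, because of C7–H and the furyl diene.

39 to 38: ring A is opened at O1–C5, which turns the Z C5=C6 ylidene into the C5≡C6 alkyne. Ring and alkene geometry disappear together, and C7 is merely propargylic in everything that precedes. The forward step must deliver oxygen to C5 (5-exo) anti to the metal, and it needs the carboxyl group cis to the alkynyl group across C3=C4.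

38 to 37 to 36 to 35: functional group changes only (acid from ester, enol ether from β-keto ester, ketone from alcohol). The demand falls on the O-methylation of 36, which must occur on oxygen and give the 2E enol ether.

35 to 32 and 33: the C3–C4 bond is cut as an aldol. This brings in C2, C3 and the C3 methyl as a cheap propionate. The two new centers are lost again on oxidation, so only 1,2-addition to the ynal is required.

32 to 30: the C4–C5 bond is cut, C4 coming from a formamide. The forward step needs selective metalation of the alkyne C–H in the presence of furan C–H bonds.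

30 to 18 and 28: the C13=C14 double bond is cut, dividing the molecule into the chiral chain and the bis-furan. It is cut at this stage, before ring A exists, so that neither hydride nor strong base is used once the lactone and the allylic C7 are in place. The forward olefination must be E-selective.

18 to 17 to 14 and 15: the C11=C12 double bond is cut back to a methyl ketone and a two-carbon phosphonate at the amide oxidation level, which gives the enal after one reduction. The demand is E-selectivity at a methyl ketone, which is only moderate and relies on separation.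

14 to 13: the ketone is masked as a dioxolane, needed for all organometallic steps before it.

13 to 8 and 9: the C6–C7 bond is cut (key step). The alkyne is traced to a secondary boronic ester and a two-carbon vinyl carbamate. The demand is complete retention at C7.

8 to 4 and 5: the C7–C8 bond is cut. C7 and its methyl come from 5 as a chiral carbenoid, the chain from the achiral primary boronate. The demand is reagent control of the carbenoid configuration; the sparteine enantiomer must be chosen to give S.

4 to 2 to 1: C–B bond from the Grignard reagent of the ketalised chloroketone.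

28 to 27 to 26 to 25: C–P bond by Arbuzov reaction of the bromide, which comes from the alcohol and its silyl ether.

25 to 23 and 24: the bond between the CH2 group and C3 of ring C is cut as an sp3–sp2 cross-coupling. 23 goes back through 22 and 20 to the symmetric diester 19, desymmetrised by monosilylation.

## Other disconnections considered

Alternative 1: The cut lies inside rings B and C. The silyl ether A1 (the same compound as 25) is traced to the bis(3,6-dihydro-1,2-dioxine) A2, the double singlet-oxygen [4+2] adduct of the cross-conjugated tetraene A3. In the forward key step, base opens both peroxides (Kornblum–DeLaMare) to γ-hydroxy enals, which cyclodehydrate, each forming one C–O bond.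
- In its favour: both heteroaromatic rings are made in one operation from non-aromatic material, with no palladium and no boronic acid. In ring construction it is clearly better than the chosen key step, which closes no ring.
- Against it here: it addresses only the bis-furan, which the chosen plan reaches in four routine steps from 19. A3 is a dendralene-type polyene prone to dimerisation, and it must take up two equivalents of singlet oxygen without ene reactions. A2 is a bis-peroxide with the attendant hazard.
- Comparison: A1 would join the chosen route at step 12 and leave C7 and ring A untouched, so the two plans are complementary rather than competing. In step count to 25 it is at best equal, because A3 itself needs several C–C bond-forming steps.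

Alternative 2: The cut is the O1–C2 bond of ring A with a change of ring size. The methyl tetronate A4 is traced to the 4-hydroxycyclobutenone A5, made by adding a chiral homoallylic organometallic to the squarate-derived dione A6. In the forward key step Pb(OAc)4 oxidises the tertiary alcohol, the bond between carbinol and carbonyl carbon breaks, the oxygen recloses on the acyl carbon, and loss of acetic acid gives the ylidene.
- In its favour: ring A arrives complete, with the C3 methyl, the C4 methoxy group and the C5=C6 bond, in two steps from A6. That is shorter than the seven steps the chosen plan spends on ring A, and it avoids the enol ether geometry problem of step 19. The terminal alkene of A4 would also allow the C11=C12 alkene to come from a stereodefined vinyl partner, which is better than the moderately selective step 6.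
- Against it here: C7 must be bought or made separately in a β-branched organometallic. The Z geometry rests on a thermodynamic preference in the elimination rather than on a stereospecific addition. Stoichiometric lead is required. The base-sensitive ylidene lactone with its allylic C7 is formed early and must survive the whole chain extension.
- Comparison: it is the better plan for ring A and probably for step count. The chosen plan is the better one for absolute control at C7 (reagent control, then stereospecific transfer) and for keeping the sensitive ring to the last two steps.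

Alternative 3: The cut is at the C2–C3 and C4–C5 bonds of ring B. The ester A7 is traced to 4-phenyloxazole A8 and the ynoate A9. The forward key step is a thermal [4+2] across the oxazole, followed by retro-[4+2] with loss of an aryl nitrile.
- In its favour: the 3,4-substitution pattern of ring B is unambiguous, and A7 is one reduction away from 26, so 26 would be reached in about three to four steps against five (steps 8–12). On step count for the bis-furan it is equal or slightly better.
- Against it here: the cycloaddition needs high temperature. A9 is a skipped ynoate that can isomerise to an allene, and its own furan ring is a competing diene. Like alternative 1 it does nothing for C7 or ring A.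
- Comparison: it could replace steps 8–12 without changing the rest. The chosen cross-coupling is milder and uses purchasable partners; the cycloaddition is more convergent in ring synthesis.

Key step: step 4

Remarks on the chemistry (assumptions):
- Configuration check: 8, 13 and the target carry the same spatial arrangement at C7 (S in each), so retention in step 4 is what is needed.
- Sparteine enantiomer: (−)-sparteine removes the pro-S hydrogen of 5 and would lead to the R boronate. Step 3 therefore uses (+)-sparteine, assumed purchasable.
- Step 4 is counted as one step because 12 is carried on crude.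

## Steps

Step 1
Reactants: 1 5-chloropentan-2-one
Product: 2 2-(3-chloropropyl)-2-methyl-1,3-dioxolane
Conditions: ethylene glycol, TsOH·H2O (cat.), toluene, reflux, Dean–Stark
Reagents that add atoms: ethylene glycol, OCCO
Why: Acid-catalysed ketalisation driven by azeotropic removal of water; the ketone must be masked for the magnesium, organolithium and lithium amide steps that follow, and the primary chloride is inert here.

Step 2
Reactants: 2 2-(3-chloropropyl)-2-methyl-1,3-dioxolane
Product: 4 4,4,5,5-tetramethyl-2-[3-(2-methyl-1,3-dioxolan-2-yl)propyl]-1,3,2-dioxaborolane, via Grignard reagent 3 (not isolated)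
Conditions: Mg, BrCH2CH2Br (cat.), THF, reflux; then iPrOBpin, THF, −78 °C → rt; aq. NH4Cl
Reagents that add atoms: 2-isopropoxy-4,4,5,5-tetramethyl-1,3,2-dioxaborolane, CC(C)OB1OC(C)(C)C(C)(C)O1
Why: Grignard formation from the primary chloride (the dioxolane tolerates magnesium halide) and electrophilic borylation; low temperature and the hindered pinacol borate stop the reaction after one alkyl transfer.

Step 3
Reactants: 5 ethyl N,N-diisopropylcarbamate; 4 4,4,5,5-tetramethyl-2-[3-(2-methyl-1,3-dioxolan-2-yl)propyl]-1,3,2-dioxaborolane
Product: 8 4,4,5,5-tetramethyl-2-[(2S)-5-(2-methyl-1,3-dioxolan-2-yl)pentan-2-yl]-1,3,2-dioxaborolane, via lithiated ethyl carbamate 6 (not isolated), via boronate complex 7 (not isolated)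
Conditions: 5, (+)-sparteine, s-BuLi, Et2O, −78 °C, 5 h; 4, −78 °C, 1 h; MgBr2·OEt2, then reflux, 16 h
Reagents that add atoms: none
Why: Lithiation–borylation: (+)-sparteine directs s-BuLi to the pro-R hydrogen of 5 to give the configurationally stable R carbenoid 6, boron is taken up with retention to give 7, and the primary alkyl group then shifts from boron to carbon with inversion as carbamate leaves, which sets C7 as S. MgBr2·OEt2 speeds the 1,2-shift of pinacol boronate complexes, and the ketal already tolerated magnesium halide in step 2.

Step 4
Reactants: 9 vinyl N,N-diisopropylcarbamate; 8 4,4,5,5-tetramethyl-2-[(2S)-5-(2-methyl-1,3-dioxolan-2-yl)pentan-2-yl]-1,3,2-dioxaborolane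
Product: 13 2-methyl-2-[(4S)-4-methylhex-5-ynyl]-1,3-dioxolane, via lithiated vinyl carbamate 10 (not isolated), via vinylboronate complex 11 (not isolated), via vinyl carbamate 12 (not isolated)
Conditions: 9, LiN(iPr)2, THF, −78 °C; 8, −78 °C; I2, MeOH, −78 °C, then NaOMe, → rt; aq. Na2S2O3 wash, crude 12 dried; LiN(iPr)2 (3 equiv), THF, −78 °C → rt; aq. NH4Cl
Reagents that add atoms: none
Why: This is a Zweifel-type 1,2-metallate rearrangement followed by carbamate elimination, the known enantiospecific alkynylation of secondary boronic esters: LiN(iPr)2 lithiates 9 at the α-vinyl position to give 10, which adds to boron of 8 to give the tetracoordinate complex 11. Iodine activates the electron-rich vinyl group of 11 and the C7 alkyl group shifts from boron to the neighbouring carbon, forming the C6–C7 bond; methoxide then attacks boron, and anti elimination of boron and iodide releases the 1,1-disubstituted vinyl carbamate 12. Excess LiN(iPr)2 removes a vinylic hydrogen of 12 and expels lithium carbamate in a 1,2-elimination, and the alkyne is held as its acetylide until work-up. No ring is closed and no new stereocenter is created; the one stereochemical demand is complete retention at C7, which is inherent in a concerted shift of the sp3 carbon with its bonding pair, with no radical or carbanion at C7. Chemoselectivity requires that the secondary alkyl group migrates and not a pinacol oxygen, which the poor migratory aptitude of the diol oxygens secures, and that 10 adds to boron before it decomposes, which the low temperature and the accessible Bpin group secure. The dioxolane is inert to lithium amide, to iodine in methanol once methoxide buffers the acid, and to the acetylide. Because 12 is 1,1-disubstituted, no alkene geometry has to be controlled before the elimination.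

Step 5
Reactants: 13 2-methyl-2-[(4S)-4-methylhex-5-ynyl]-1,3-dioxolane
Product: 14 (6S)-6-methyloct-7-yn-2-one
Conditions: 1 M HCl, THF, rt
Reagents that add atoms: water, O
Why: Acid-catalysed ketal hydrolysis; the terminal alkyne and the propargylic center are unaffected by dilute acid at room temperature (the product is volatile and is concentrated with care).

Step 6
Reactants: 14 (6S)-6-methyloct-7-yn-2-one; 15 diethyl [2-[methoxy(methyl)amino]-2-oxoethyl]phosphonate
Product: 17 (2E,7S)-N-methoxy-N,3,7-trimethylnon-2-en-8-ynamide, via sodium phosphonate carbanion 16 (not isolated)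
Conditions: 15, NaH, THF, 0 °C; 14, rt → reflux
Reagents that add atoms: none
Why: Horner–Wadsworth–Emmons olefination of a methyl ketone; reversible addition places the longer chain trans to the carboxamide, so the E isomer should predominate and the minor Z isomer is removed by chromatography here or after step 7. The stabilised carbanion 16 is too weak a base to deprotonate the alkyne.

Step 7
Reactants: 17 (2E,7S)-N-methoxy-N,3,7-trimethylnon-2-en-8-ynamide
Product: 18 (2E,7S)-3,7-dimethylnon-2-en-8-ynal
Conditions: iBu2AlH, THF, −78 °C; aq. potassium sodium tartrate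
Reagents that add atoms: none
Why: Reduction of an N-methoxy-N-methyl amide stops at a chelated aluminium hemiaminal that releases the aldehyde only on work-up, so neither over-reduction nor 1,4-reduction is expected; alkyne and alkene do not react at −78 °C.

Step 8
Reactants: 19 dimethyl furan-3,4-dicarboxylate
Product: 20 furan-3,4-diyldimethanol
Conditions: LiAlH4, THF, 0 °C → rt; aq. NaOH work-up
Reagents that add atoms: none
Why: Hydride reduction of both esters to the primary alcohols; the furan ring is inert to LiAlH4.

Step 9
Reactants: 20 furan-3,4-diyldimethanol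
Product: 22 [4-[[tert-butyl(dimethyl)silyl]oxymethyl]furan-3-yl]methanol, via monosodium alkoxide 21 (not isolated)
Conditions: NaH (1.0 equiv), THF, 0 °C → rt; TBSCl (1.0 equiv)
Reagents that add atoms: tert-butyl(chloro)dimethylsilane, CC(C)(C)[Si](C)(C)Cl
Why: Monosilylation of a symmetric diol through its sparingly soluble monosodium alkoxide, which is silylated before a second deprotonation takes place; recovered diol and bis-ether are recycled.

Step 10
Reactants: 22 [4-[[tert-butyl(dimethyl)silyl]oxymethyl]furan-3-yl]methanol
Product: 23 [4-(bromomethyl)furan-3-yl]methoxy-tert-butyl-dimethylsilane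
Conditions: CBr4, PPh3, CH2Cl2, 0 °C; short silica plug, used at once
Reagents that add atoms: tetrabromomethane, BrC(Br)(Br)Br
Why: Appel bromination under near-neutral conditions, which spares the silyl ether and the acid-sensitive furan; the labile furylmethyl bromide is not stored.

Step 11
Reactants: 23 [4-(bromomethyl)furan-3-yl]methoxy-tert-butyl-dimethylsilane; 24 furan-3-ylboronic acid
Product: 25 tert-butyl-[[4-(furan-3-ylmethyl)furan-3-yl]methoxy]dimethylsilane
Conditions: PdCl2(dppf) (5 mol %), Cs2CO3, THF/H2O (10:1), 70 °C
Reagents that add atoms: none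
Why: sp3–sp2 Suzuki–Miyaura coupling of a benzylic-type bromide, which adds readily to zerovalent palladium and has no β-hydrogen, with a heteroarylboronic acid; this joins the CH2 group to ring C.

Step 12
Reactants: 25 tert-butyl-[[4-(furan-3-ylmethyl)furan-3-yl]methoxy]dimethylsilane
Product: 26 [4-(furan-3-ylmethyl)furan-3-yl]methanol
Conditions: Bu4NF, THF, 0 °C → rt
Reagents that add atoms: none
Why: Fluoride cleavage of the silyl ether under non-acidic conditions that leave both furans untouched.

Step 13
Reactants: 26 [4-(furan-3-ylmethyl)furan-3-yl]methanol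
Product: 27 3-(bromomethyl)-4-(furan-3-ylmethyl)furan
Conditions: CBr4, PPh3 (slight deficit), CH2Cl2, 0 °C; short silica plug, used at once
Reagents that add atoms: tetrabromomethane, BrC(Br)(Br)Br
Why: Appel bromination as in step 10; a slight deficit of phosphine and immediate filtration keep free PPh3 out of the next step.

Step 14
Reactants: 27 3-(bromomethyl)-4-(furan-3-ylmethyl)furan
Product: 28 diethyl [[4-(furan-3-ylmethyl)furan-3-yl]methyl]phosphonate
Conditions: P(OEt)3 (neat), 110 °C; excess removed in vacuo
Reagents that add atoms: triethyl phosphite, CCOP(OCC)OCC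
Why: Michaelis–Arbuzov reaction of a reactive benzylic-type bromide; bromoethane distils off and no acid or base is involved.

Step 15
Reactants: 28 diethyl [[4-(furan-3-ylmethyl)furan-3-yl]methyl]phosphonate; 18 (2E,7S)-3,7-dimethylnon-2-en-8-ynal
Product: 30 3-[(1E,3E,8S)-4,8-dimethyldeca-1,3-dien-9-ynyl]-4-(furan-3-ylmethyl)furan, via potassium phosphonate carbanion 29 (not isolated)
Conditions: 28, KN(SiMe3)2 (0.95 equiv to 28), THF, −78 °C; 18, −78 °C → rt
Reagents that add atoms: none
Why: Horner–Wadsworth–Emmons olefination with a semi-stabilised benzylic-type phosphonate, which gives E alkenes as in stilbene syntheses and so should set C13=C14 as E. The carbanion is pre-formed with the base as limiting reagent, so no free base remains to enolise the enal or deprotonate the alkyne. The union is made before ring A exists, so no strong base is needed later.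

Step 16
Reactants: 30 3-[(1E,3E,8S)-4,8-dimethyldeca-1,3-dien-9-ynyl]-4-(furan-3-ylmethyl)furan
Product: 32 (4S,8E,10E)-11-[4-(furan-3-ylmethyl)furan-3-yl]-4,8-dimethylundeca-8,10-dien-2-ynal, via lithium acetylide 31 (not isolated)
Conditions: n-BuLi (1.05 equiv), THF, −78 °C; DMF, −78 → 0 °C; inverse quench into cold aq. KH2PO4
Reagents that add atoms: N,N-dimethylformamide, CN(C)C=O
Why: Formylation of a lithium acetylide; the alkyne C–H is far more acidic than the furan α-hydrogens or the bis-furyl CH2, and the buffered inverse quench prevents addition of dimethylamine to the ynal.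

Step 17
Reactants: 33 methyl propanoate; 32 (4S,8E,10E)-11-[4-(furan-3-ylmethyl)furan-3-yl]-4,8-dimethylundeca-8,10-dien-2-ynal
Product: 35 methyl (6S,10E,12E)-13-[4-(furan-3-ylmethyl)furan-3-yl]-3-hydroxy-2,6,10-trimethyltrideca-10,12-dien-4-ynoate (mixture of C2/C3 diastereomers), via lithium ester enolate 34 (not isolated)
Conditions: 33, LiN(iPr)2, THF, −78 °C; 32, −78 °C; aq. NH4Cl at −78 °C
Reagents that add atoms: none
Why: Aldol addition of a lithium ester enolate to an ynal goes 1,2 at low temperature; the two new centers need no control because both become sp2 in steps 18 and 19, and C7 is not deprotonated by the enolate.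

Step 18
Reactants: 35 methyl (6S,10E,12E)-13-[4-(furan-3-ylmethyl)furan-3-yl]-3-hydroxy-2,6,10-trimethyltrideca-10,12-dien-4-ynoate
Product: 36 methyl (6S,10E,12E)-13-[4-(furan-3-ylmethyl)furan-3-yl]-2,6,10-trimethyl-3-oxotrideca-10,12-dien-4-ynoate
Conditions: Dess–Martin periodinane, NaHCO3, CH2Cl2, 0 °C → rt
Reagents that add atoms: none
Why: Buffered hypervalent iodine oxidation of the propargylic alcohol to the alkynyl β-keto ester; the neutral conditions spare the furans and the diene.

Step 19
Reactants: 36 methyl (6S,10E,12E)-13-[4-(furan-3-ylmethyl)furan-3-yl]-2,6,10-trimethyl-3-oxotrideca-10,12-dien-4-ynoate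
Product: 37 methyl (2E,6S,10E,12E)-13-[4-(furan-3-ylmethyl)furan-3-yl]-3-methoxy-2,6,10-trimethyltrideca-2,10,12-trien-4-ynoate
Conditions: Me2SO4, Cs2CO3, DMF, 0 °C → rt
Reagents that add atoms: dimethyl sulfate, COS(=O)(=O)OC
Why: O-Alkylation of a dissociated cesium enolate by a hard methylating agent in a dipolar aprotic solvent; the free enolate prefers the dipole-minimised W shape, so the methoxy group should end trans to the ester and the alkynyl group cis to it (2E), the geometry that step 21 needs, and C2 is already substituted, which disfavours C-methylation.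

Step 20
Reactants: 37 methyl (2E,6S,10E,12E)-13-[4-(furan-3-ylmethyl)furan-3-yl]-3-methoxy-2,6,10-trimethyltrideca-2,10,12-trien-4-ynoate
Product: 38 (2E,6S,10E,12E)-13-[4-(furan-3-ylmethyl)furan-3-yl]-3-methoxy-2,6,10-trimethyltrideca-2,10,12-trien-4-ynoic acid
Conditions: LiOH, THF/MeOH/H2O, rt → 40 °C; aq. NaH2PO4/H3PO4 to pH 4
Reagents that add atoms: lithium hydroxide, [Li+].[OH-]
Why: Saponification of the β-methoxyacrylate ester at the acyl carbon; the carboxylate formed does not acidify the propargylic C7–H, and acidification only to pH 4 protects the enol ether and the furans.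

Step 21
Reactants: 38 (2E,6S,10E,12E)-13-[4-(furan-3-ylmethyl)furan-3-yl]-3-methoxy-2,6,10-trimethyltrideca-2,10,12-trien-4-ynoic acid
Product: 39 (5Z)-5-[(2S,6E,8E)-9-[4-(furan-3-ylmethyl)furan-3-yl]-2,6-dimethylnona-6,8-dienylidene]-4-methoxy-3-methylfuran-2(5H)-one
Conditions: AgNO3 (10 mol %), MeOH, rt, dark
Reagents that add atoms: none
Why: Silver-catalysed 5-exo-dig cycloisomerisation of a 2-en-4-ynoic acid: monovalent silver activates the alkyne, the carboxyl oxygen adds to C5 anti to the metal, and protodemetalation with retention puts H on C6 trans to O1, so C5=C6 is Z. C7 is not involved.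

Step 22
Reactants: 39 (5Z)-5-[(2S,6E,8E)-9-[4-(furan-3-ylmethyl)furan-3-yl]-2,6-dimethylnona-6,8-dienylidene]-4-methoxy-3-methylfuran-2(5H)-one
Product: 40 (5Z)-5-[(2S,6E,8E)-9-[4-(furan-3-ylmethyl)furan-3-yl]-2,6-dimethylnona-6,8-dienylidene]-4-hydroxy-3-methylfuran-2(5H)-one
Conditions: LiCl, DMSO, 50 °C; aq. NaH2PO4/H3PO4 to pH 3
Reagents that add atoms: none
Why: SN2 demethylation by chloride at the methyl group of the vinylogous carbonate, with the tetronate as a good leaving group; the medium is neither basic nor strongly acidic, so C7, the ylidene and the furyl diene should survive.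

## Compound list

1 | 5-chloropentan-2-one | CC(=O)CCCCl | starting material
2 | 2-(3-chloropropyl)-2-methyl-1,3-dioxolane | CC1(CCCCl)OCCO1 | intermediate
3 | [3-(2-methyl-1,3-dioxolan-2-yl)propyl]magnesium chloride | CC1(CCC[Mg]Cl)OCCO1 | intermediate (not isolated)
4 | 4,4,5,5-tetramethyl-2-[3-(2-methyl-1,3-dioxolan-2-yl)propyl]-1,3,2-dioxaborolane | CC1(CCCB2OC(C)(C)C(C)(C)O2)OCCO1 | intermediate
5 | ethyl N,N-diisopropylcarbamate | CCOC(=O)N(C(C)C)C(C)C | starting material
6 | [(1R)-1-lithioethyl] N,N-diisopropylcarbamate, (+)-sparteine complex | C[C@@H]([Li])OC(=O)N(C(C)C)C(C)C | intermediate (not isolated)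
7 | lithium boronate complex of 4 with 6 (B in place of Li, carbamate retained) | [Li+].C[C@H](OC(=O)N(C(C)C)C(C)C)[B-]1(CCCC2(C)OCCO2)OC(C)(C)C(C)(C)O1 | intermediate (not isolated)
8 | 4,4,5,5-tetramethyl-2-[(2S)-5-(2-methyl-1,3-dioxolan-2-yl)pentan-2-yl]-1,3,2-dioxaborolane | CC1(C)OB([C@@H](C)CCCC2(C)OCCO2)OC1(C)C | intermediate
9 | vinyl N,N-diisopropylcarbamate | C=COC(=O)N(C(C)C)C(C)C | starting material
10 | 1-lithiovinyl N,N-diisopropylcarbamate | [Li]C(=C)OC(=O)N(C(C)C)C(C)C | intermediate (not isolated)
11 | lithium vinylboronate complex of 8 with 10 | [Li+].C=C(OC(=O)N(C(C)C)C(C)C)[B-]1([C@@H](C)CCCC2(C)OCCO2)OC(C)(C)C(C)(C)O1 | intermediate (not isolated)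
12 | [(3S)-3-methyl-6-(2-methyl-1,3-dioxolan-2-yl)hex-1-en-2-yl] N,N-diisopropylcarbamate | C=C(OC(=O)N(C(C)C)C(C)C)[C@@H](C)CCCC1(C)OCCO1 | intermediate (not isolated)
13 | 2-methyl-2-[(4S)-4-methylhex-5-ynyl]-1,3-dioxolane | C#C[C@@H](C)CCCC1(C)OCCO1 | intermediate
14 | (6S)-6-methyloct-7-yn-2-one | C#C[C@@H](C)CCCC(C)=O | intermediate
15 | diethyl [2-[methoxy(methyl)amino]-2-oxoethyl]phosphonate | CCOP(=O)(CC(=O)N(C)OC)OCC | starting material
16 | sodium salt of the α-carbanion of 15 | [Na+].CCOP(=O)([CH-]C(=O)N(C)OC)OCC | intermediate (not isolated)
17 | (2E,7S)-N-methoxy-N,3,7-trimethylnon-2-en-8-ynamide | C#C[C@@H](C)CCC/C(C)=C/C(=O)N(C)OC | intermediate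
18 | (2E,7S)-3,7-dimethylnon-2-en-8-ynal | C#C[C@@H](C)CCC/C(C)=C/C=O | intermediate
19 | dimethyl furan-3,4-dicarboxylate | COC(=O)c1cocc1C(=O)OC | starting material
20 | furan-3,4-diyldimethanol | OCc1cocc1CO | intermediate
21 | monosodium alkoxide of 20 | [Na+].[O-]Cc1cocc1CO | intermediate (not isolated)
22 | [4-[[tert-butyl(dimethyl)silyl]oxymethyl]furan-3-yl]methanol | CC(C)(C)[Si](C)(C)OCc1cocc1CO | intermediate
23 | [4-(bromomethyl)furan-3-yl]methoxy-tert-butyl-dimethylsilane | CC(C)(C)[Si](C)(C)OCc1cocc1CBr | intermediate
24 | furan-3-ylboronic acid | OB(O)c1ccoc1 | starting material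
25 | tert-butyl-[[4-(furan-3-ylmethyl)furan-3-yl]methoxy]dimethylsilane | CC(C)(C)[Si](C)(C)OCc1cocc1Cc1ccoc1 | intermediate
26 | [4-(furan-3-ylmethyl)furan-3-yl]methanol | OCc1cocc1Cc1ccoc1 | intermediate
27 | 3-(bromomethyl)-4-(furan-3-ylmethyl)furan | BrCc1cocc1Cc1ccoc1 | intermediate
28 | diethyl [[4-(furan-3-ylmethyl)furan-3-yl]methyl]phosphonate | CCOP(=O)(Cc1cocc1Cc1ccoc1)OCC | intermediate
29 | potassium salt of the α-carbanion of 28 | [K+].CCOP(=O)([CH-]c1cocc1Cc1ccoc1)OCC | intermediate (not isolated)
30 | 3-[(1E,3E,8S)-4,8-dimethyldeca-1,3-dien-9-ynyl]-4-(furan-3-ylmethyl)furan | C#C[C@@H](C)CCC/C(C)=C/C=C/c1cocc1Cc1ccoc1 | intermediate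
31 | lithium acetylide of 30 | [Li]C#C[C@@H](C)CCC/C(C)=C/C=C/c1cocc1Cc1ccoc1 | intermediate (not isolated)
32 | (4S,8E,10E)-11-[4-(furan-3-ylmethyl)furan-3-yl]-4,8-dimethylundeca-8,10-dien-2-ynal | O=CC#C[C@@H](C)CCC/C(C)=C/C=C/c1cocc1Cc1ccoc1 | intermediate
33 | methyl propanoate | CCC(=O)OC | starting material
34 | lithium (Z)-1-methoxyprop-1-en-1-olate | [Li+].C/C=C(/[O-])OC | intermediate (not isolated)
35 | methyl (6S,10E,12E)-13-[4-(furan-3-ylmethyl)furan-3-yl]-3-hydroxy-2,6,10-trimethyltrideca-10,12-dien-4-ynoate (C2/C3 diastereomers) | COC(=O)C(C)C(O)C#C[C@@H](C)CCC/C(C)=C/C=C/c1cocc1Cc1ccoc1 | intermediate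
36 | methyl (6S,10E,12E)-13-[4-(furan-3-ylmethyl)furan-3-yl]-2,6,10-trimethyl-3-oxotrideca-10,12-dien-4-ynoate (C2 epimers, partly enolised) | COC(=O)C(C)C(=O)C#C[C@@H](C)CCC/C(C)=C/C=C/c1cocc1Cc1ccoc1 | intermediate
37 | methyl (2E,6S,10E,12E)-13-[4-(furan-3-ylmethyl)furan-3-yl]-3-methoxy-2,6,10-trimethyltrideca-2,10,12-trien-4-ynoate | COC(=O)/C(C)=C(/OC)C#C[C@@H](C)CCC/C(C)=C/C=C/c1cocc1Cc1ccoc1 | intermediate
38 | (2E,6S,10E,12E)-13-[4-(furan-3-ylmethyl)furan-3-yl]-3-methoxy-2,6,10-trimethyltrideca-2,10,12-trien-4-ynoic acid | OC(=O)/C(C)=C(/OC)C#C[C@@H](C)CCC/C(C)=C/C=C/c1cocc1Cc1ccoc1 | intermediate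
39 | (5Z)-5-[(2S,6E,8E)-9-[4-(furan-3-ylmethyl)furan-3-yl]-2,6-dimethylnona-6,8-dienylidene]-4-methoxy-3-methylfuran-2(5H)-one | CC1=C(OC)/C(=C/[C@@H](C)CCC/C(C)=C/C=C/c2cocc2Cc2ccoc2)OC1=O | intermediate
40 | (5Z)-5-[(2S,6E,8E)-9-[4-(furan-3-ylmethyl)furan-3-yl]-2,6-dimethylnona-6,8-dienylidene]-4-hydroxy-3-methylfuran-2(5H)-one | CC1=C(O)/C(=C/[C@@H](C)CCC/C(C)=C/C=C/c2cocc2Cc2ccoc2)OC1=O | target

## Step count and least certain steps

Total: 22 steps. Longest linear sequence: 15 steps (steps 1–7 and 15–22 from 1; the branch from 19 through steps 8–14 and 15–22 is equally long).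

**Step 4 (key step).** The most likely failure is incomplete formation of complex 11, because the lithiated vinyl carbamate 10 can rearrange before it adds to the hindered secondary boronate. A second risk is partial loss of the ketal if acid from the iodination is not buffered. The fallback sets out from 8 and returns at 13:
- Matteson homologation of 8 with LiCHCl2 (THF, −100 °C → rt) moves C7 from boron to carbon with retention and should give 2-[(2S)-1-chloro-2-methyl-5-(2-methyl-1,3-dioxolan-2-yl)pentyl]-4,4,5,5-tetramethyl-1,3,2-dioxaborolane F1.
- Buffered oxidation (NaBO3, THF/H2O) converts it to (2S)-2-methyl-5-(2-methyl-1,3-dioxolan-2-yl)pentanal F2.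
- Seyferth–Gilbert homologation with the Ohira–Bestmann reagent (K2CO3, MeOH, 0 °C) then gives 13.
- The C6–C7 bond is still made by a boron-to-carbon shift, but the alkyne carbon C5 arrives separately. The weak point is α-epimerisation of the aldehyde.

**Step 19.** The process at risk is the site and geometry of enolate alkylation: methylation on C2, formation of the enol ether with the ester cis to methoxy, or cyclisation of the enolate oxygen onto the ynone before it is methylated. The fallback avoids the enol ether altogether; it sets out from 35 and returns at 40: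
- Saponification (LiOH, THF/H2O, 0 °C) gives (6S,10E,12E)-13-[4-(furan-3-ylmethyl)furan-3-yl]-3-hydroxy-2,6,10-trimethyltrideca-10,12-dien-4-ynoic acid F8.
- Silver-catalysed 5-exo-dig lactonisation (AgNO3 cat., MeOH), for which a 4-ynoic acid with sp3 carbons in the tether has no 6-endo bias, gives (5Z)-5-[(2S,6E,8E)-9-[4-(furan-3-ylmethyl)furan-3-yl]-2,6-dimethylnona-6,8-dienylidene]-4-hydroxy-3-methyloxolan-2-one F9.
- Oxidation of the allylic alcohol (Dess–Martin periodinane, NaHCO3, or MnO2) gives the 2,4-dione, which enolises to 40.
- This is two steps shorter and also makes steps 20–22 unnecessary. It is held in reserve because β-elimination of water from the hydroxy lactone and oxidation in the presence of the free tetronic acid are less well charted than the methyl ether route.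

**Step 3.** The risk is erosion of enantiomeric purity if deprotonation under (+)-sparteine is incomplete or the complex is not fully formed, and slow 1,2-migration that leaves 4 mixed with 8. The fallback exchanges the roles of the partners so that the common (−)-sparteine gives the same S product; it sets out from 2 (through 3) and returns at 8:
- Grignard reagent 3 with paraformaldehyde gives 4-(2-methyl-1,3-dioxolan-2-yl)butan-1-ol F3.
- iPr2NCOCl, Et3N (CH2Cl2, reflux) gives 4-(2-methyl-1,3-dioxolan-2-yl)butyl N,N-diisopropylcarbamate F4.
- Lithiation with s-BuLi/(−)-sparteine (Et2O, −78 °C), trapping with methylboronic acid pinacol ester and 1,2-shift of the methyl group (MgBr2·OEt2, reflux) gives 8. Boron enters with retention and methyl with inversion, which again places C7 as S.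

**Step 6.** The process at risk is poor E/Z discrimination at the methyl ketone, combined with isomers that are hard to separate as amides. The fallback moves the separation to a stage where such isomers separate readily; it sets out from 14 and returns at 18:
- Triethyl phosphonoacetate/NaH gives ethyl (2E,7S)-3,7-dimethylnon-2-en-8-ynoate F5.
- iBu2AlH (CH2Cl2, −78 °C) gives (2E,7S)-3,7-dimethylnon-2-en-8-yn-1-ol F6, which is freed from its Z isomer by chromatography.
- MnO2 (CH2Cl2) gives 18, at the cost of one extra step.

**Step 11.** The risk is hydrolysis or homocoupling of the labile furylmethyl bromide and protodeboronation of 24 under aqueous base. The fallback reverses the polarity under anhydrous conditions; it sets out from 23 and returns at 25: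
- 3-Bromofuran is converted by n-BuLi (−78 °C) and ZnCl2 into furan-3-ylzinc chloride F7.
- Negishi coupling with 23 (Pd(PPh3)4 cat., THF, rt) gives 25.

## Further compounds

F1 | step 4 | 2-[(2S)-1-chloro-2-methyl-5-(2-methyl-1,3-dioxolan-2-yl)pentyl]-4,4,5,5-tetramethyl-1,3,2-dioxaborolane (C1 epimers) | CC1(C)OB(C(Cl)[C@@H](C)CCCC2(C)OCCO2)OC1(C)C
F2 | step 4 | (2S)-2-methyl-5-(2-methyl-1,3-dioxolan-2-yl)pentanal | O=C[C@@H](C)CCCC1(C)OCCO1
F3 | step 3 | 4-(2-methyl-1,3-dioxolan-2-yl)butan-1-ol | CC1(CCCCO)OCCO1
F4 | step 3 | 4-(2-methyl-1,3-dioxolan-2-yl)butyl N,N-diisopropylcarbamate | CC1(CCCCOC(=O)N(C(C)C)C(C)C)OCCO1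
F5 | step 6 | ethyl (2E,7S)-3,7-dimethylnon-2-en-8-ynoate | C#C[C@@H](C)CCC/C(C)=C/C(=O)OCC
F6 | step 6 | (2E,7S)-3,7-dimethylnon-2-en-8-yn-1-ol | C#C[C@@H](C)CCC/C(C)=C/CO
F7 | step 11 | furan-3-ylzinc chloride | Cl[Zn]c1ccoc1
F8 | step 19 | (6S,10E,12E)-13-[4-(furan-3-ylmethyl)furan-3-yl]-3-hydroxy-2,6,10-trimethyltrideca-10,12-dien-4-ynoic acid (C2/C3 diastereomers) | OC(=O)C(C)C(O)C#C[C@@H](C)CCC/C(C)=C/C=C/c1cocc1Cc1ccoc1
F9 | step 19 | (5Z)-5-[(2S,6E,8E)-9-[4-(furan-3-ylmethyl)furan-3-yl]-2,6-dimethylnona-6,8-dienylidene]-4-hydroxy-3-methyloxolan-2-one (C3/C4 diastereomers) | CC1C(O)/C(=C/[C@@H](C)CCC/C(C)=C/C=C/c2cocc2Cc2ccoc2)OC1=O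
A1 | alternative 1 | tert-butyl-[[4-(furan-3-ylmethyl)furan-3-yl]methoxy]dimethylsilane (identical with 25) | CC(C)(C)[Si](C)(C)OCc1cocc1Cc1ccoc1
A2 | alternative 1 | tert-butyl-[[5-(3,6-dihydro-1,2-dioxin-4-ylmethyl)-3,6-dihydro-1,2-dioxin-4-yl]methoxy]dimethylsilane | CC(C)(C)[Si](C)(C)OCC1=C(CC2=CCOOC2)COOC1
A3 | alternative 1 | tert-butyl-dimethyl-(2,3,5-trimethylidenehept-6-enoxy)silane | C=CC(=C)CC(=C)C(=C)CO[Si](C)(C)C(C)(C)C
A4 | alternative 2 | (5Z)-4-methoxy-3-methyl-5-[(2S)-2-methylpent-4-enylidene]furan-2(5H)-one | CC1=C(OC)/C(=C/[C@@H](C)CC=C)OC1=O
A5 | alternative 2 | 4-hydroxy-3-methoxy-2-methyl-4-[(2S)-2-methylpent-4-enyl]cyclobut-2-en-1-one (epimers at C4) | CC1=C(OC)C(O)(C[C@@H](C)CC=C)C1=O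
A6 | alternative 2 | 3-methoxy-4-methylcyclobut-3-ene-1,2-dione | CC1=C(OC)C(=O)C1=O
A7 | alternative 3 | ethyl 4-(furan-3-ylmethyl)furan-3-carboxylate | CCOC(=O)c1cocc1Cc1ccoc1
A8 | alternative 3 | 4-phenyloxazole | c1ccc(-c2cocn2)cc1
A9 | alternative 3 | ethyl 4-(furan-3-yl)but-2-ynoate | CCOC(=O)C#CCc1ccoc1
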